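The earlier runs and the new flask come from a simulation for substances that don't exist; the scatter is artificial.

The amounts first: gamma and beta each hold 0.16 M of starting material, between the charges of the earlier winter and midnight runs. Gamma is read at 4.0 min, beta at 12 min.

| flask | starting material | remark | time |
|---|---|---|---|
| winter | 0.11 M | run made earlier |  |
| midnight | 0.24 M | run made earlier |  |
| gamma | 0.16 M |  | 4.0 min |
| beta | 0.16 M |  | 12 min |

| run | time / min | target / % | intermediate C / % | intermediate A / % | over-reaction product / % | starting material / % |
|---|---|---|---|---|---|---|
| winter | 0.500 | 1.1 | 0 | 34.2 | 0.5 | 58.7 |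
| winter | 1.00 | 0 | 2.4 | 51.2 | 0 | 34.7 |
| winter | 1.50 | 1.0 | 6.1 | 59.2 | 1.0 | 21.0 |
| winter | 2.00 | 2.8 | 8.3 | 60.9 | 0.7 | 13.3 |
| winter | 2.50 | 5.2 | 10.1 | 62.4 | 1.9 | 7.4 |
| winter | 3.00 | 4.1 | 13.3 | 60.5 | 4.5 | 5.8 |
| midnight | 0.500 | 0.8 | 0 | 31.8 | 0.6 | 52.1 |
| midnight | 1.00 | 0.3 | 3.5 | 45.3 | 1.6 | 29.7 |
| midnight | 1.50 | 0 | 4.0 | 52.7 | 0.4 | 18.2 |
| midnight | 2.00 | 1.1 | 9.0 | 55.7 | 0.9 | 11.4 |
| midnight | 2.50 | 3.7 | 10.4 | 55.9 | 2.5 | 7.7 |
| midnight | 3.00 | 4.3 | 12.8 | 54.8 | 2.2 | 3.7 |

(each reading ± 1 percentage point)

- percentages count the starting material that a species holds: one homo dimer counts as two
- target is meant together with its crystals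
- solid, in amounts per volume of the solution: crystals
- what may be going on: 2 starting material -> homo dimer; intermediate B -> intermediate C; target -> over-reaction product; intermediate A -> intermediate B; intermediate C -> target; starting material -> intermediate A; crystals <-> target

- which of these there is most of at the end, counted by the starting material in it, gamma (intermediate C / over-reaction product / intermediate A / target)
- which of these there is most of at the end, counted by the starting material in it, beta (intermediate C / over-reaction product / intermediate A / target)
- amount of the one of these that there is most of at the end, in percent of the starting material charged, gamma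
- amount of the one of these that there is most of at the end, in percent of the starting material charged, beta

At 3.00 min intermediate A is the most plentiful of the read species in both earlier runs, the resting state of this chain, so I count its half-lives. I call h the half-life of intermediate A, the time in which its own loss halves it. For each run I add up what is read past it at 3.00 min (intermediate C, target, over-reaction product) and divide by the area under its curve. That reads a loss constant k of 0.147 /min in the winter run and 0.144 /min in the midnight run, with the scatter of the readings in it. With their mean, h = ln(2)/k = 4.77 min.

Now the question turned round: what would keep intermediate A ahead in beta? The two runs average 57.6% of it at 3.00 min, and 83.0% over the read species, of which intermediate C and target hold 17.2%. If that total stays and those two hold that much at the end, intermediate A ties with over-reaction product at 32.9%. Counted from 3.00 min, that needs a half-life of 11.1 min, longer than h.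

So I count on. From 3.00 min, beta gets 1.89 half-lives, which by my count leaves 15.6% of intermediate A, less than the tie, so I expect over-reaction product to lead. Gamma gets 0.210 half-lives, which by my count leaves 49.9% of intermediate A, so I expect it to lead there.

The forecast says intermediate A at 52% for gamma, more than my figure, and over-reaction product at 50% for beta, “leaving over-reaction product near 50%”.

Gamma gives intermediate A at 51.6%, and beta gives over-reaction product at 56.2%.

    2 starting material → homo dimer (k = 0.0180 /M/s)
    intermediate B → intermediate C (k = 0.110 /s)
    target → over-reaction product (k = 0.0130 /s)
    intermediate A → intermediate B (k = 0.00260 /s)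
    intermediate C → target (k = 0.00820 /s)
    starting material → intermediate A (k = 0.0150 /s)
    crystals ⇌ target, rate k7*(cs7 - [target]) while solid is left; crystals form when [target] > cs7 (solubility = 0.150 M, k = 0.0340 /s)

Both leaders stand as forecast, but over-reaction product in beta lies 6.2 percentage points above the forecast, and intermediate A there holds 15.5%, against my count of 15.6%. The same count on beta left until 30 min gives 5.66 half-lives and 1.14% of intermediate A. That flask holds 0.936% of intermediate A and 82.9% of over-reaction product.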